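# Proposed total synthesis of eryvarin F via late formation of ring B from an acyclic diketone chain

Numbering used throughout: 1 tribromoresorcinol; 2 its bis(methoxymethyl) ether; 3 prenyl bromide; 4, 6, 10 aryllithiums; 5 monoprenyl dibromide; 7 diprenyl bromide; 8 diacid chloride; 9 bis-amide; 11, 19 tetrahedral adducts; 12 aryl ketone; 13 diol; 14 mono-ether; 15 enaminone; 16 chromone amide; 17 methoxy enone; 18 its enolate; 20 diketone precursor; 21 bis-enolate; 22 ring-closed dienediolate; 23 protected product; 24 eryvarin F. Ring B carbons are C1' (ether carbon) to C6'.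

## Analysis of the target

Eryvarin F is a chromen-4-one (rings A and C) whose C3 carries an ether oxygen to a 2,4-dihydroxyphenyl ring B, so it is a 3-aryloxychromone and not an isoflavone. Ring A is fully substituted except for C5: 3-methylbut-2-enyl groups on C6 and C8 flank the C7 hydroxyl. There is no stereocentre; the problem is regiochemistry and chemoselectivity. The sensitive groups are the two trisubstituted alkenes (acid-induced cyclisation onto a neighbouring phenol, electrophilic oxidants), C2 of the chromone (ring opening by hard nucleophiles) and ring B, an electron-rich mono-ether of a 1,2,4-trioxygenated benzene that oxidises easily. The difficulty is twofold: four contiguous substituents on ring A must be placed without ambiguity, and the C3–O–C1' ether joins an enol oxygen to an electron-rich arene, which no substitution on a preformed ring B makes easily. The strategy rests on ring B: oxygen on C1', C2' and C4' and hydrogen on C3', C5' and C6' is the pattern of a 1-alkoxyhexane-2,4-dione whose C6' is at the aldehyde level, so one C1'–C6' bond and loss of one alcohol give the resorcinol. A second feature helps the approach: the run C4–C3–O–C1'–C2' has the skeleton of 2,2'-oxydiacetic acid, so the C3 oxygen and both carbons beside it can come from one bought piece.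

## Retrosynthetic reasoning

24 to 23. The last bond cut is the O7–acetal bond. One methoxymethyl group is kept on O7 until the end so that the two enolate steps before it run on a substrate with no acidic phenol; ring B needs no protection because it does not yet exist.

23 to 20 (key disconnection). Ring B is cut at C1'–C6', which unfolds it into the open chain 20, a 1,3-diketone ending in a beta-methoxy enone. Cutting here and not at the C3–O or O–C1' ether bonds avoids any coupling of an enol oxygen with an electron-rich aryl partner and any protected, trioxygenated ring B building block. Forward, a hindered amide base must take 20 to bis-enolate 21, C1' must bond to C6' (22), and the methoxy group must leave so that the ring aromatises.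

20 to 16 and 17. The chain is cut at C2'–C3'. This splits it into the four-carbon enone 17, which brings C3' to C6' with the enol ether in place, and the amide 16 as acyl donor. Attaching a complete six-carbon chain to a C3 hydroxyl by O-alkylation was rejected: a chain with a leaving group on C1' beside the 1,3-dicarbonyl unit would close from its own enolate oxygen onto C1' to a five-membered ring as soon as base is present. Forward, the enolate 18 has to acylate once at the amide and leave the chromone alone.

16 to 14. Ring C is cut at O1–C2 and C2–C3, removing C2 as a one-carbon unit at the formate level. The gain is that C3 already carries its ether oxygen in 14, so the chromone forms directly at the right oxidation level. Oxidising a finished ring C at C3 would not be compatible with two electron-rich alkenes.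

14 to 13 to 12. These are protecting-group changes only. Both acetals of 12 are removed and the C4 oxygen alone is re-protected, using the hydrogen bond that ties the C2 hydroxyl to the ketone. A selective removal of only one acetal from 12 would be shorter but is less certain.

12 to 7 and 9; 9 to 8. The aryl–carbonyl bond (the later C4–C4a) is cut to give aryl bromide 7 and the symmetric bis-amide 9, made in one step from 8. A single addition to 9 delivers the ketone, the C3 oxygen, C1' and the second amide for the later chain extension.

7 to 5 to 2 (with 3), and 2 to 1. The two aryl–CH2 bonds are cut in turn. The three bromines of 1 mark exactly the three ring positions that must carry carbon. Bromine–lithium exchange is preferred to direct deprotonation because it is faster than removal of the benzylic–allylic protons of a prenyl group already present. It is preferred to electrophilic prenylation of a free ring A phenol because that gives mixtures of C- and O-alkylation at several sites.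

## Alternatives that were turned down

Alternative 1: Rings A and C are cut at C5–C6, C8–C8a and O1–C2. This leads to the symmetric ketone 2,10-dimethylundeca-2,9-dien-6-one A2 and the tri-electrophile methyl 4-[2,4-bis(methoxymethoxy)phenoxy]-5-(dimethylamino)-2-[(dimethylamino)methylidene]-3-oxopent-4-enoate A3. In the forward step, doubly deprotonated A2 would attack one aminomethylene carbon and the ester carbon of A3, ring A would aromatise, and the new C8a oxygen would close onto the second aminomethylene carbon to give 3-[2,4-bis(methoxymethoxy)phenoxy]-7-hydroxy-6,8-bis(3-methylbut-2-enyl)chromen-4-one A1. From A1 only the two ring B acetals would remain to be removed.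
- For: both prenyl positions follow from the symmetry of A2 without any aromatic substitution, two rings form in one flask, and the route is more convergent and probably shorter than the chosen one.
- Against: A3 offers three electrophilic carbons and a ketone to two secondary carbanions and one oxygen. Nothing in the structure forces the first attack onto the right aminomethylene carbon, and a wrong order puts the aryloxy group on the benzene ring. A3 must also be assembled by a double aminomethylenation, and its ring B enters as a protected, separately prepared trioxygenated arene.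
- Comparison: the chosen route forms only one bond in its key step, but ring size fixes its regiochemistry, and ring B needs neither a preformed arene nor protecting groups.

Alternative 2: Ring A is cut at C5–C6 and C4a–C8a. The diene 1-methoxy-2,4-bis(3-methylbut-2-enyl)-1,3-bis(trimethylsilyloxy)buta-1,3-diene A5 would add to the ynone 1-[2,4-bis(methoxymethoxy)phenoxy]but-3-yn-2-one A6. Loss of the methoxy and silyl groups would give 2-[2,4-bis(methoxymethoxy)phenoxy]-1-[2,4-dihydroxy-3,5-bis(3-methylbut-2-enyl)phenyl]ethanone A4.
- For: this is the alternative closest to established arene syntheses, and the polarity of the two partners fixes the regiochemistry. A4 has both ring A phenols free beside the ketone, so it needs neither organolithium steps on ring A nor the protecting-group change of steps 6 and 7. On these points it is stronger than the chosen route.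
- Against: A5 is substituted at C2 and C4, so it is hindered, slow to reach the reactive conformation and easily hydrolysed. A6 is a base-sensitive acetylenic ketone. Ring B is again built separately and protected. After A4, ring C closure and removal of two acetals remain.
- Comparison: the chosen route accepts a less precedented key step and gets ring B from the cheap enone 17 at the very end, with no oxidation-prone arene carried through the synthesis.

Alternative 3: Ring C is cut at C3–C4 and O1–C2. Irradiation of 7-(methoxymethoxy)-2,2-dimethyl-6,8-bis(3-methylbut-2-enyl)-1,3-benzodioxin-4-one A8 would open the acetal ring to the ketene 3-(methoxymethoxy)-2,4-bis(3-methylbut-2-enyl)-6-(oxomethylidene)cyclohexa-2,4-dien-1-one A10. The enamine (E)-2-[2,4-bis(methoxymethoxy)phenoxy]-N,N-dimethylethenamine A9 would trap it at its oxygen-bearing carbon, and closure of O1 onto C2 with loss of the amino group would give 3-[2,4-bis(methoxymethoxy)phenoxy]-7-(methoxymethoxy)-6,8-bis(3-methylbut-2-enyl)chromen-4-one A7.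
- For: two complete halves are joined under neutral conditions, and A7 is one deprotection operation from the target. This is the shortest end-game of all four plans.
- Against: A8 needs the same regiodefined placement of two prenyl groups on ring A as the chosen route, plus a carboxyl group, so ring A is no easier. A10 can add to A9 in a four-membered cycloaddition instead of C-acylation, and A9 is a hydrolytically labile enamine. The chromone A7 absorbs the light that generates A10. Three acetals must be removed by acid beside two prenyl groups.
- Comparison: the chosen route needs the same single deprotection after its key step and a few more steps before it, but it requires no photochemistry, no preformed ring B, and only one acetal at the end.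

Key step: step 10

## Route

Remark on the chemistry: 2,4,6-tribromobenzene-1,3-diol 1 is taken to be a commercial compound, and the 1,3-diketone 20 is drawn in the diketo form although it should exist largely as an enol.

Step 1
Reactants: 1 2,4,6-tribromobenzene-1,3-diol
Product: 2 1,3,5-tribromo-2,4-bis(methoxymethoxy)benzene
Conditions: NaH (2.4 equiv), MOMCl (2.4 equiv), DMF, 0 °C → rt
Reagents that add atoms: chloromethyl methyl ether, COCCl
Why: Williamson-type O-alkylation of both phenoxides; the flanking bromines make the phenols acidic and the small, very reactive chloromethyl ether still reaches the hindered oxygens. The acetals later stabilise the adjacent aryllithiums and survive every basic step.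

Step 2
Reactants: 2 1,3,5-tribromo-2,4-bis(methoxymethoxy)benzene; 3 1-bromo-3-methylbut-2-ene
Product: 5 1,5-dibromo-2,4-bis(methoxymethoxy)-3-(3-methylbut-2-enyl)benzene, via aryllithium 4 (not isolated)
Conditions: n-BuLi (1.05 equiv), THF, −78 °C; then CuBr·SMe2 (10 mol %), 3 (1.2 equiv), −78 → 0 °C
Reagents that add atoms: none
Why: Bromine–lithium exchange followed by copper-catalysed allylic substitution; exchange should occur at the bromine between the two acetal oxygens, where the carbanion of 4 is stabilised inductively and by chelation from both sides. The arylcopper species attacks the unhindered CH2 end of 3 and not its fully substituted gamma carbon, so the linear prenyl group results; no bromine is ortho to lithium, so an aryne cannot form.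

Step 3
Reactants: 5 1,5-dibromo-2,4-bis(methoxymethoxy)-3-(3-methylbut-2-enyl)benzene; 3 1-bromo-3-methylbut-2-ene
Product: 7 1-bromo-2,4-bis(methoxymethoxy)-3,5-bis(3-methylbut-2-enyl)benzene, via aryllithium 6 (not isolated)
Conditions: n-BuLi (1.05 equiv), THF, −78 °C; then CuBr·SMe2 (10 mol %), 3 (1.2 equiv), −78 → 0 °C
Reagents that add atoms: none
Why: The same exchange–allylation sequence on one of the two equivalent bromines of 5; the monolithiated, electron-rich ring resists a second exchange. Exchange at −78 °C outruns removal of the benzylic–allylic protons of the prenyl group already present.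

Step 4
Reactants: 8 2,2'-oxydiacetyl chloride
Product: 9 N,N'-dimethoxy-N,N'-dimethyl-2,2'-oxydiacetamide
Conditions: MeNHOMe·HCl (2.2 equiv), K2CO3 (aq), CH2Cl2, 0 °C
Reagents that add atoms: N,O-dimethylhydroxylamine hydrochloride, CNOC.Cl
Why: Schotten–Baumann amide formation at both acid chloride groups; the N-methoxy-N-methylamide is the standard acyl donor for a single addition of an organolithium or an enolate.

Step 5
Reactants: 7 1-bromo-2,4-bis(methoxymethoxy)-3,5-bis(3-methylbut-2-enyl)benzene; 9 N,N'-dimethoxy-N,N'-dimethyl-2,2'-oxydiacetamide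
Product: 12 2-{2-[2,4-bis(methoxymethoxy)-3,5-bis(3-methylbut-2-enyl)phenyl]-2-oxoethoxy}-N-methoxy-N-methylacetamide, via aryllithium 10 (not isolated), via tetrahedral adduct 11 (not isolated)
Conditions: n-BuLi (1.05 equiv), THF, −78 °C; added to 9 (3 equiv), THF, −78 → 0 °C; aq. NH4Cl
Reagents that add atoms: none
Why: Weinreb ketone synthesis: aryllithium 10 adds once to one amide group of 9, which is kept in excess by inverse addition, and the lithium chelate 11 does not collapse before work-up, so no over-addition occurs at that carbonyl. The step forms the later C4–C4a bond and brings in the C3 oxygen, C1' and the second amide.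

Step 6
Reactants: 12 2-{2-[2,4-bis(methoxymethoxy)-3,5-bis(3-methylbut-2-enyl)phenyl]-2-oxoethoxy}-N-methoxy-N-methylacetamide
Product: 13 2-{2-[2,4-dihydroxy-3,5-bis(3-methylbut-2-enyl)phenyl]-2-oxoethoxy}-N-methoxy-N-methylacetamide
Conditions: HCl (1 M), MeOH, rt
Reagents that add atoms: none
Why: Acid-catalysed methanolysis of both aryl acetals; ketone and amide are inert to dilute acid at room temperature, and the acyl group lowers the tendency of the freed phenols to add to the prenyl double bonds.

Step 7
Reactants: 13 2-{2-[2,4-dihydroxy-3,5-bis(3-methylbut-2-enyl)phenyl]-2-oxoethoxy}-N-methoxy-N-methylacetamide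
Product: 14 2-{2-[2-hydroxy-4-(methoxymethoxy)-3,5-bis(3-methylbut-2-enyl)phenyl]-2-oxoethoxy}-N-methoxy-N-methylacetamide
Conditions: MOMCl (1.1 equiv), K2CO3, acetone, rt
Reagents that add atoms: chloromethyl methyl ether, COCCl
Why: Selective O-alkylation: the C2 hydroxyl is held in a hydrogen bond to the ketone and stays free, while the more acidic C4 hydroxyl para to the carbonyl reacts; this differentiation is routine for 2,4-dihydroxyaryl ketones.

Step 8
Reactants: 14 2-{2-[2-hydroxy-4-(methoxymethoxy)-3,5-bis(3-methylbut-2-enyl)phenyl]-2-oxoethoxy}-N-methoxy-N-methylacetamide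
Product: 16 N-methoxy-2-{[7-(methoxymethoxy)-6,8-bis(3-methylbut-2-enyl)-4-oxochromen-3-yl]oxy}-N-methylacetamide, via enaminone 15 (not isolated)
Conditions: Me2NCH(OMe)2 (3 equiv), toluene, 95 °C
Reagents that add atoms: N,N-dimethylformamide dimethyl acetal, COC(OC)N(C)C
Why: Chromone synthesis from a 2-hydroxyaryl ketone and a formamide acetal: condensation at the only CH2 beside the ketone gives enaminone 15, and 6-endo addition of the phenol oxygen to the aminomethylene carbon with loss of the amine closes ring C. The alpha carbon already carries the ether oxygen, so no oxidation is needed beside the prenyl groups, and the amide CH2 is not acidic enough to condense.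

Step 9
Reactants: 16 N-methoxy-2-{[7-(methoxymethoxy)-6,8-bis(3-methylbut-2-enyl)-4-oxochromen-3-yl]oxy}-N-methylacetamide; 17 (E)-4-methoxybut-3-en-2-one
Product: 20 (E)-6-methoxy-1-{[7-(methoxymethoxy)-6,8-bis(3-methylbut-2-enyl)-4-oxochromen-3-yl]oxy}hex-5-ene-2,4-dione, via lithium enolate 18 (not isolated), via tetrahedral adduct 19 (not isolated)
Conditions: 17 (3.0 equiv), LiN(SiMe3)2 (2.9 equiv), THF, −78 °C; then 16, −78 → −20 °C; aq. NH4Cl
Reagents that add atoms: none
Why: Claisen-type acylation of a ketone enolate by a Weinreb amide: the kinetic enolate 18, formed at the methyl group of 17, adds to the inductively activated alpha-alkoxy amide, and adduct 19 releases the 1,3-diketone on work-up. The chromone is a vinylogous ester whose C2 is further deactivated by the 3-alkoxy group, so the amide should be the most electrophilic site; strong acid is avoided because it would close 20 to a 4-pyranone.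

Step 10
Reactants: 20 (E)-6-methoxy-1-{[7-(methoxymethoxy)-6,8-bis(3-methylbut-2-enyl)-4-oxochromen-3-yl]oxy}hex-5-ene-2,4-dione
Product: 23 3-(2,4-dihydroxyphenoxy)-7-(methoxymethoxy)-6,8-bis(3-methylbut-2-enyl)chromen-4-one, via bis-enolate 21 (not isolated), via dienediolate 22 (not isolated)
Conditions: LiN(SiMe3)2 (2.5 equiv), THF, Ar, −78 °C → rt; aq. NH4Cl
Reagents that add atoms: none
Why: Proposed new method: the first equivalent of base removes a C3' proton between the two carbonyls and the second removes a C1' proton, the only other sp3 C–H beside a carbonyl and one acidified by the ether oxygen, to give bis-enolate 21, a 1,3,5-triene from C1' to C6'. C1' then bonds to C6', the carbon that carries the methoxy group, in a 6-endo-trig closure that can be drawn either as a conjugate addition or as a disrotatory six-electron electrocyclisation accelerated by the two oxido groups; this closes ring B as dienediolate 22. Methoxide then leaves from C6' by E1cB from the C4' enolate of 22, and removal of the remaining C1' proton from the cyclohexadienone so formed gives the dilithium resorcinolate, which the work-up protonates to 23; aromatisation is irreversible and should draw even a small equilibrium share of 21 through. The closest known reaction types are the base-induced aldol folding of 3,5-dioxo carbonyl chains into resorcinols and arene syntheses by electrocyclisation of a triene followed by loss of an alcohol; closure of a 1,3-diketone dianion onto a beta-alkoxy enone terminus of the same chain has not been described. No stereocentre is set, since the two sp3 centres of 22 vanish on aromatisation. The step needs attack from C1' and not C3', and C- rather than O-cyclisation: C3' could reach C6' only through a four-membered ring and C5' is vinylic, while the charge-dense C1' carbon of the dianion should outrun the enolate oxygen, whose closure onto C6' would give a 4-pyranone. The silylamide is too hindered to add to the chromone and too weak to metalate C2–H or the benzylic CH2 groups, and the 3-alkoxy group lowers the electrophilicity of C2.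

Step 11
Reactants: 23 3-(2,4-dihydroxyphenoxy)-7-(methoxymethoxy)-6,8-bis(3-methylbut-2-enyl)chromen-4-one
Product: 24 3-(2,4-dihydroxyphenoxy)-7-hydroxy-6,8-bis(3-methylbut-2-enyl)chromen-4-one (eryvarin F)
Conditions: HCl (1 M), MeOH/THF, rt → 40 °C
Reagents that add atoms: none
Why: Acid-catalysed methanolysis of the single aryl acetal; chromone, ether link and resorcinol are stable to dilute acid, and the mild conditions are chosen so that acetal cleavage precedes any addition of the freed C7 hydroxyl to a flanking prenyl double bond.

## Compound list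

1 | 2,4,6-tribromobenzene-1,3-diol | Oc1c(Br)cc(Br)c(O)c1Br | starting material
2 | 1,3,5-tribromo-2,4-bis(methoxymethoxy)benzene | COCOc1c(Br)cc(Br)c(OCOC)c1Br | intermediate
3 | 1-bromo-3-methylbut-2-ene | CC(C)=CCBr | starting material
4 | [3,5-dibromo-2,6-bis(methoxymethoxy)phenyl]lithium | [Li]c1c(OCOC)c(Br)cc(Br)c1OCOC | intermediate
5 | 1,5-dibromo-2,4-bis(methoxymethoxy)-3-(3-methylbut-2-enyl)benzene | COCOc1c(Br)cc(Br)c(OCOC)c1CC=C(C)C | intermediate
6 | [5-bromo-2,4-bis(methoxymethoxy)-3-(3-methylbut-2-enyl)phenyl]lithium | [Li]c1cc(Br)c(OCOC)c(CC=C(C)C)c1OCOC | intermediate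
7 | 1-bromo-2,4-bis(methoxymethoxy)-3,5-bis(3-methylbut-2-enyl)benzene | COCOc1c(Br)cc(CC=C(C)C)c(OCOC)c1CC=C(C)C | intermediate
8 | 2,2'-oxydiacetyl chloride | O=C(Cl)COCC(=O)Cl | starting material
9 | N,N'-dimethoxy-N,N'-dimethyl-2,2'-oxydiacetamide | CON(C)C(=O)COCC(=O)N(C)OC | intermediate
10 | [2,4-bis(methoxymethoxy)-3,5-bis(3-methylbut-2-enyl)phenyl]lithium | [Li]c1cc(CC=C(C)C)c(OCOC)c(CC=C(C)C)c1OCOC | intermediate
11 | lithium alkoxide of the hemiaminal from 10 and 9 (racemic, transient) | [Li]OC(COCC(=O)N(C)OC)(N(C)OC)c1cc(CC=C(C)C)c(OCOC)c(CC=C(C)C)c1OCOC | intermediate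
12 | 2-{2-[2,4-bis(methoxymethoxy)-3,5-bis(3-methylbut-2-enyl)phenyl]-2-oxoethoxy}-N-methoxy-N-methylacetamide | CON(C)C(=O)COCC(=O)c1cc(CC=C(C)C)c(OCOC)c(CC=C(C)C)c1OCOC | intermediate
13 | 2-{2-[2,4-dihydroxy-3,5-bis(3-methylbut-2-enyl)phenyl]-2-oxoethoxy}-N-methoxy-N-methylacetamide | CON(C)C(=O)COCC(=O)c1cc(CC=C(C)C)c(O)c(CC=C(C)C)c1O | intermediate
14 | 2-{2-[2-hydroxy-4-(methoxymethoxy)-3,5-bis(3-methylbut-2-enyl)phenyl]-2-oxoethoxy}-N-methoxy-N-methylacetamide | CON(C)C(=O)COCC(=O)c1cc(CC=C(C)C)c(OCOC)c(CC=C(C)C)c1O | intermediate
15 | 2-({3-(dimethylamino)-1-[2-hydroxy-4-(methoxymethoxy)-3,5-bis(3-methylbut-2-enyl)phenyl]-1-oxoprop-2-en-2-yl}oxy)-N-methoxy-N-methylacetamide (alkene geometry not fixed) | CON(C)C(=O)COC(=CN(C)C)C(=O)c1cc(CC=C(C)C)c(OCOC)c(CC=C(C)C)c1O | intermediate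
16 | N-methoxy-2-{[7-(methoxymethoxy)-6,8-bis(3-methylbut-2-enyl)-4-oxochromen-3-yl]oxy}-N-methylacetamide | CON(C)C(=O)COc1coc2c(CC=C(C)C)c(OCOC)c(CC=C(C)C)cc2c1=O | intermediate
17 | (E)-4-methoxybut-3-en-2-one | CO/C=C/C(C)=O | starting material
18 | lithium (E)-4-methoxybuta-1,3-dien-2-olate | C=C(O[Li])/C=C/OC | intermediate
19 | lithium alkoxide of the hemiaminal from 18 and 16 (racemic, transient) | CO/C=C/C(=O)CC(O[Li])(N(C)OC)COc1coc2c(CC=C(C)C)c(OCOC)c(CC=C(C)C)cc2c1=O | intermediate
20 | (E)-6-methoxy-1-{[7-(methoxymethoxy)-6,8-bis(3-methylbut-2-enyl)-4-oxochromen-3-yl]oxy}hex-5-ene-2,4-dione | CO/C=C/C(=O)CC(=O)COc1coc2c(CC=C(C)C)c(OCOC)c(CC=C(C)C)cc2c1=O | intermediate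
21 | dilithium (5E)-6-methoxy-1-{[7-(methoxymethoxy)-6,8-bis(3-methylbut-2-enyl)-4-oxochromen-3-yl]oxy}hexa-1,3,5-triene-2,4-diolate (enolate geometries not fixed) | CO/C=C/C(O[Li])=CC(O[Li])=COc1coc2c(CC=C(C)C)c(OCOC)c(CC=C(C)C)cc2c1=O | intermediate
22 | dilithium 5-methoxy-6-{[7-(methoxymethoxy)-6,8-bis(3-methylbut-2-enyl)-4-oxochromen-3-yl]oxy}cyclohexa-1,3-diene-1,3-diolate (two transient sp3 centres, configuration not fixed) | COC1C=C(O[Li])C=C(O[Li])C1Oc1coc2c(CC=C(C)C)c(OCOC)c(CC=C(C)C)cc2c1=O | intermediate
23 | 3-(2,4-dihydroxyphenoxy)-7-(methoxymethoxy)-6,8-bis(3-methylbut-2-enyl)chromen-4-one | COCOc1c(CC=C(C)C)cc2c(=O)c(Oc3ccc(O)cc3O)coc2c1CC=C(C)C | intermediate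
24 | 3-(2,4-dihydroxyphenoxy)-7-hydroxy-6,8-bis(3-methylbut-2-enyl)chromen-4-one (eryvarin F) | CC(C)=CCc1cc2c(=O)c(Oc3ccc(O)cc3O)coc2c(CC=C(C)C)c1O | target

## Step count and least certain steps

Total: 11 steps. Longest linear sequence: 10 steps (steps 1, 2, 3, 5, 6, 7, 8, 9, 10, 11, from 1 to 24); step 4 is a one-step side branch.

Step 10 (key step). Three processes are most likely to interfere. The first is O-cyclisation: an enolate oxygen closes onto C6' with loss of the methoxy group and gives a 4-pyranone, because the lithium chelate of the diketonate holds the chain in a U shape in which C1' points away from C6'. The second is incomplete second deprotonation at C1'. The third is reversible conjugate addition of the stabilised C3' carbanion, or of the released methoxide, to C2 of the chromone. A potassium counter-ion with a crown ether would loosen the chelate, but the real fallback builds ring B by known chemistry; it sets out from 7 and returns at 24. Commercial 2,4-dihydroxybenzaldehyde is protected with NaH and MOMCl to give 2,4-bis(methoxymethoxy)benzaldehyde F1. Baeyer–Villiger oxidation of F1 with mCPBA gives 2,4-bis(methoxymethoxy)phenyl formate F2, and methanolysis of F2 (K2CO3, MeOH) gives 2,4-bis(methoxymethoxy)phenol F3. O-Alkylation of F3 with 2-chloro-N-methoxy-N-methylacetamide (K2CO3, DMF) gives 2-[2,4-bis(methoxymethoxy)phenoxy]-N-methoxy-N-methylacetamide F4. Aryllithium 10, generated from 7 as in step 5, adds once to F4 to give 2-[2,4-bis(methoxymethoxy)phenoxy]-1-[2,4-bis(methoxymethoxy)-3,5-bis(3-methylbut-2-enyl)phenyl]ethanone F5. Dilute HCl in MeOH removes the four acetals of F5 to give 1-[2,4-dihydroxy-3,5-bis(3-methylbut-2-enyl)phenyl]-2-(2,4-dihydroxyphenoxy)ethanone F6. Condensation of F6 with N,N-dimethylformamide dimethyl acetal in THF at 60 °C, the known route from aryloxymethyl 2-hydroxyaryl ketones to 3-aryloxychromones, closes ring C and gives 24.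

Step 9. The enolate 18 may add too slowly to the amide at temperatures where it is stable, it may instead exchange protons with 16, and 20 may cyclise to a pyranone on acidic silica. The fallback uses a more electrophilic partner; it sets out from 16 and returns at 20. (C5H5)2Zr(H)Cl in THF at rt reduces the amide of 16 to 2-{[7-(methoxymethoxy)-6,8-bis(3-methylbut-2-enyl)-4-oxochromen-3-yl]oxy}acetaldehyde F7. Aldol addition of 18 to F7 at −78 °C gives racemic (E)-5-hydroxy-1-methoxy-6-{[7-(methoxymethoxy)-6,8-bis(3-methylbut-2-enyl)-4-oxochromen-3-yl]oxy}hex-1-en-3-one F8. Dess–Martin oxidation of the secondary alcohol of F8 gives 20.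

Step 5. The aryllithium may add at both amide ends of 9 in spite of the excess, or be quenched by proton transfer from a benzylic–allylic CH2 before it meets the electrophile. The fallback replaces the statistical mono-addition by a ring opening that can occur only once; it sets out from 7 and returns at 12. Aryllithium 10 is added at −78 °C to 1,4-dioxane-2,6-dione (diglycolic anhydride) to give 2-{2-[2,4-bis(methoxymethoxy)-3,5-bis(3-methylbut-2-enyl)phenyl]-2-oxoethoxy}acetic acid F9; the carboxylate formed on ring opening protects the second carbonyl. Amide coupling of F9 with N,O-dimethylhydroxylamine hydrochloride (carbonyldiimidazole, CH2Cl2) gives 12.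

Step 11. Acid may add the freed C7 hydroxyl across a flanking prenyl double bond (chroman formation) faster than expected, since ring A of 23 is more electron-rich than that of 12 in step 6. The fallback uses a protecting group that is removed without acid; it sets out from 13 and returns at 24. Selective O-allylation of 13 (allyl bromide, K2CO3, acetone) gives 2-{2-[2-hydroxy-3,5-bis(3-methylbut-2-enyl)-4-(prop-2-enyloxy)phenyl]-2-oxoethoxy}-N-methoxy-N-methylacetamide F10. The conditions of step 8 convert F10 into N-methoxy-N-methyl-2-{[6,8-bis(3-methylbut-2-enyl)-4-oxo-7-(prop-2-enyloxy)chromen-3-yl]oxy}acetamide F11. The conditions of step 9 convert F11 into (E)-6-methoxy-1-{[6,8-bis(3-methylbut-2-enyl)-4-oxo-7-(prop-2-enyloxy)chromen-3-yl]oxy}hex-5-ene-2,4-dione F12. The conditions of step 10 convert F12 into 3-(2,4-dihydroxyphenoxy)-6,8-bis(3-methylbut-2-enyl)-7-(prop-2-enyloxy)chromen-4-one F13. Pd(PPh3)4 (zerovalent palladium, 5 mol %) and morpholine in THF at rt remove the allyl group of F13 and give 24; the trisubstituted prenyl alkenes do not form allyl complexes under these conditions.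

## Further compounds

F1 | step 10 | 2,4-bis(methoxymethoxy)benzaldehyde | COCOc1ccc(C=O)c(OCOC)c1
F2 | step 10 | 2,4-bis(methoxymethoxy)phenyl formate | COCOc1ccc(OC=O)c(OCOC)c1
F3 | step 10 | 2,4-bis(methoxymethoxy)phenol | COCOc1ccc(O)c(OCOC)c1
F4 | step 10 | 2-[2,4-bis(methoxymethoxy)phenoxy]-N-methoxy-N-methylacetamide | CON(C)C(=O)COc1ccc(OCOC)cc1OCOC
F5 | step 10 | 2-[2,4-bis(methoxymethoxy)phenoxy]-1-[2,4-bis(methoxymethoxy)-3,5-bis(3-methylbut-2-enyl)phenyl]ethanone | COCOc1ccc(OCC(=O)c2cc(CC=C(C)C)c(OCOC)c(CC=C(C)C)c2OCOC)c(OCOC)c1
F6 | step 10 | 1-[2,4-dihydroxy-3,5-bis(3-methylbut-2-enyl)phenyl]-2-(2,4-dihydroxyphenoxy)ethanone | CC(C)=CCc1cc(C(=O)COc2ccc(O)cc2O)c(O)c(CC=C(C)C)c1O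
F7 | step 9 | 2-{[7-(methoxymethoxy)-6,8-bis(3-methylbut-2-enyl)-4-oxochromen-3-yl]oxy}acetaldehyde | O=CCOc1coc2c(CC=C(C)C)c(OCOC)c(CC=C(C)C)cc2c1=O
F8 | step 9 | (E)-5-hydroxy-1-methoxy-6-{[7-(methoxymethoxy)-6,8-bis(3-methylbut-2-enyl)-4-oxochromen-3-yl]oxy}hex-1-en-3-one (racemic) | CO/C=C/C(=O)CC(O)COc1coc2c(CC=C(C)C)c(OCOC)c(CC=C(C)C)cc2c1=O
F9 | step 5 | 2-{2-[2,4-bis(methoxymethoxy)-3,5-bis(3-methylbut-2-enyl)phenyl]-2-oxoethoxy}acetic acid | OC(=O)COCC(=O)c1cc(CC=C(C)C)c(OCOC)c(CC=C(C)C)c1OCOC
F10 | step 11 | 2-{2-[2-hydroxy-3,5-bis(3-methylbut-2-enyl)-4-(prop-2-enyloxy)phenyl]-2-oxoethoxy}-N-methoxy-N-methylacetamide | CON(C)C(=O)COCC(=O)c1cc(CC=C(C)C)c(OCC=C)c(CC=C(C)C)c1O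
F11 | step 11 | N-methoxy-N-methyl-2-{[6,8-bis(3-methylbut-2-enyl)-4-oxo-7-(prop-2-enyloxy)chromen-3-yl]oxy}acetamide | CON(C)C(=O)COc1coc2c(CC=C(C)C)c(OCC=C)c(CC=C(C)C)cc2c1=O
F12 | step 11 | (E)-6-methoxy-1-{[6,8-bis(3-methylbut-2-enyl)-4-oxo-7-(prop-2-enyloxy)chromen-3-yl]oxy}hex-5-ene-2,4-dione | CO/C=C/C(=O)CC(=O)COc1coc2c(CC=C(C)C)c(OCC=C)c(CC=C(C)C)cc2c1=O
F13 | step 11 | 3-(2,4-dihydroxyphenoxy)-6,8-bis(3-methylbut-2-enyl)-7-(prop-2-enyloxy)chromen-4-one | C=CCOc1c(CC=C(C)C)cc2c(=O)c(Oc3ccc(O)cc3O)coc2c1CC=C(C)C
A1 | alternative 1 | 3-[2,4-bis(methoxymethoxy)phenoxy]-7-hydroxy-6,8-bis(3-methylbut-2-enyl)chromen-4-one | CC(C)=CCc1cc2c(=O)c(Oc3ccc(OCOC)cc3OCOC)coc2c(CC=C(C)C)c1O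
A2 | alternative 1 | 2,10-dimethylundeca-2,9-dien-6-one | CC(C)=CCCC(=O)CCC=C(C)C
A3 | alternative 1 | methyl 4-[2,4-bis(methoxymethoxy)phenoxy]-5-(dimethylamino)-2-[(dimethylamino)methylidene]-3-oxopent-4-enoate | COC(=O)C(=CN(C)C)C(=O)C(=CN(C)C)Oc1ccc(OCOC)cc1OCOC
A4 | alternative 2 | 2-[2,4-bis(methoxymethoxy)phenoxy]-1-[2,4-dihydroxy-3,5-bis(3-methylbut-2-enyl)phenyl]ethanone | CC(C)=CCc1cc(C(=O)COc2ccc(OCOC)cc2OCOC)c(O)c(CC=C(C)C)c1O
A5 | alternative 2 | 1-methoxy-2,4-bis(3-methylbut-2-enyl)-1,3-bis(trimethylsilyloxy)buta-1,3-diene | COC(O[Si](C)(C)C)=C(CC=C(C)C)C(O[Si](C)(C)C)=CCC=C(C)C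
A6 | alternative 2 | 1-[2,4-bis(methoxymethoxy)phenoxy]but-3-yn-2-one | C#CC(=O)COc1ccc(OCOC)cc1OCOC
A7 | alternative 3 | 3-[2,4-bis(methoxymethoxy)phenoxy]-7-(methoxymethoxy)-6,8-bis(3-methylbut-2-enyl)chromen-4-one | COCOc1c(CC=C(C)C)cc2c(=O)c(Oc3ccc(OCOC)cc3OCOC)coc2c1CC=C(C)C
A8 | alternative 3 | 7-(methoxymethoxy)-2,2-dimethyl-6,8-bis(3-methylbut-2-enyl)-1,3-benzodioxin-4-one | CC1(C)OC(=O)c2cc(CC=C(C)C)c(OCOC)c(CC=C(C)C)c2O1
A9 | alternative 3 | (E)-2-[2,4-bis(methoxymethoxy)phenoxy]-N,N-dimethylethenamine | CN(C)/C=C/Oc1ccc(OCOC)cc1OCOC
A10 | alternative 3 | 3-(methoxymethoxy)-2,4-bis(3-methylbut-2-enyl)-6-(oxomethylidene)cyclohexa-2,4-dien-1-one | O=C=C1C=C(CC=C(C)C)C(OCOC)=C(CC=C(C)C)C1=O
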